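**Plan**

- Enabling feature: ring A is a 2-alkylphloroglucinol monomethyl ether. C3' carries the side-chain CH2 and lies between oxygenated C2' and C4', with C6'–OMe para to it. A siloxyalkyne R–C≡C–OSi and 3-methoxycyclobutenone assemble exactly this 2-alkyl-1,3,5-trioxygenated pattern.
- Retrosynthetic cuts, in order: (a) the O-protecting groups; (b) the aryl–carbonyl bond C1'–C(=O), leading to an aryllithium and a ring B cinnamoyl Weinreb amide (itself cut at Cα=Cβ); (c) two ring A bonds, C3' to one flanking C–O carbon and the other flanking C–O carbon to its neighbouring CH; (d) the ynol C≡C bond (one-carbon ester homologation), the tertiary C–CH3 bond, and the cyclohexene C=C of limonene.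
- Forward order: the C10 side chain is made first from (R)-limonene (steps 1–7), ring A is built on its alkyne terminus (step 9), ring B with the enone is attached last (step 14), and one acid step unmasks everything (step 15).
- Stereochemistry: the single (R) centre is C4 of (R)-limonene, carried through without ever being a reacting or enolisable position. The E-alkene comes from a Horner–Wadsworth–Emmons olefination.

Key step: step 9

Remark on the chemistry: the stereocentre of the target is read from the SMILES as (R). The CIP ranking isopropenyl > former C3 arm > former C5 arm holds from limonene to the target, so (R)-limonene gives the required enantiomer.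

**Route**

Step 1
Reactants: 1 (R)-(+)-limonene
Product: 2 (4R)-limonene 1,2-oxide (mixture of epoxide diastereomers)
Conditions: mCPBA (1.0 equiv), CH2Cl2, 0 °C
Reagents that add atoms: 3-chloroperoxybenzoic acid, O=C(OO)c1cccc(Cl)c1
Why: Prilezhaev epoxidation is fastest at the more electron-rich trisubstituted ring alkene, so one equivalent of peracid should leave the isopropenyl group untouched; the two new stereocentres are uncontrolled and need not be controlled, because step 2 destroys them, and C4 is not involved.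

Step 2
Reactants: 2 (4R)-limonene 1,2-oxide
Product: 4 (3R)-6-oxo-3-(prop-1-en-2-yl)heptanal, via limonene-1,2-diol 3 (not isolated)
Conditions: H5IO6, THF/H2O, 0 °C → rt
Reagents that add atoms: water, O
Why: Aqueous periodic acid should open the epoxide to diol 3 and cleave it in the same flask (Malaprade glycol cleavage) to the methyl ketone and the aldehyde, while the stereocentre, β to the aldehyde and without an acidic hydrogen, is not at risk.

Step 3
Reactants: 4 (3R)-6-oxo-3-(prop-1-en-2-yl)heptanal
Product: 5 (3R)-6-oxo-3-(prop-1-en-2-yl)heptanoic acid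
Conditions: NaClO2, NaH2PO4, 2-methylbut-2-ene, t-BuOH/H2O, 0 °C → rt
Reagents that add atoms: sodium chlorite, [Na+].[O-]Cl=O
Why: Pinnick oxidation, with 2-methylbut-2-ene as hypochlorite scavenger, converts the aldehyde to the acid under buffered, weakly acidic conditions that should spare the isopropenyl group and the ketone and give no opening for aldol cyclisation of the keto aldehyde.

Step 4
Reactants: 5 (3R)-6-oxo-3-(prop-1-en-2-yl)heptanoic acid
Product: 6 methyl (3R)-6-oxo-3-(prop-1-en-2-yl)heptanoate
Conditions: MeI, K2CO3, DMF, rt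
Reagents that add atoms: iodomethane, CI
Why: SN2 O-methylation of the potassium carboxylate is a standard esterification, and carbonate is too weak a base to enolise the ketone for C-methylation.

Step 5
Reactants: 6 methyl (3R)-6-oxo-3-(prop-1-en-2-yl)heptanoate
Product: 7 methyl (3R)-6-hydroxy-6-methyl-3-(prop-1-en-2-yl)heptanoate
Conditions: MeMgBr, CeCl3 (anhydrous), THF, −78 °C; aq. NH4Cl
Reagents that add atoms: methylmagnesium bromide, C[Mg]Br
Why: Organocerium addition: the oxophilic, weakly basic methylcerium reagent should add to the methyl ketone much faster than to the methyl ester and without enolisation, and the new carbinol carbon bears two identical methyl groups, so no stereocentre arises.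

Step 6
Reactants: 7 methyl (3R)-6-hydroxy-6-methyl-3-(prop-1-en-2-yl)heptanoate
Product: 8 methyl (3R)-6-methyl-3-(prop-1-en-2-yl)-6-(triethylsilyloxy)heptanoate
Conditions: Et3SiOTf, 2,6-lutidine, CH2Cl2, −78 → 0 °C
Reagents that add atoms: triethylsilyl trifluoromethanesulfonate, CC[Si](CC)(CC)OS(=O)(=O)C(F)(F)F
Why: Silyl triflate with 2,6-lutidine is the standard silylation of a hindered tertiary alcohol, and the triethylsilyl ether shields the hydroxyl from the organolithium and ketene chemistry ahead and is lost in the final acid step.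

Step 7
Reactants: 8 methyl (3R)-6-methyl-3-(prop-1-en-2-yl)-6-(triethylsilyloxy)heptanoate
Product: 11 triisopropyl{[(4R)-7-methyl-4-(prop-1-en-2-yl)-7-(triethylsilyloxy)oct-1-yn-1-yl]oxy}silane, via lithium dibromoenolate 9 (not isolated), via lithium ynolate 10 (not isolated)
Conditions: CH2Br2, lithium 2,2,6,6-tetramethylpiperidide, THF, −78 °C; then LiN(SiMe3)2; then n-BuLi, −78 °C → rt; then i-Pr3SiCl, −78 °C → rt
Reagents that add atoms: dibromomethane, BrCBr; chlorotriisopropylsilane, CC(C)[Si](Cl)(C(C)C)C(C)C
Why: Kowalski ester homologation halted at the ynolate: LiCHBr2 adds to the ester, dibromo ketone enolate 9 undergoes bromine–lithium exchange, the carbenoid rearranges on warming by 1,2-shift of the alkyl group to ynolate 10, and the bulky silyl chloride captures 10 on oxygen rather than carbon; the stereocentre is β to the ester carbon and is not touched.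

Step 8
Reactants: 12 3-ethoxycyclobut-2-en-1-one
Product: 13 3-methoxycyclobut-2-en-1-one
Conditions: MeOH (solvent), TsOH (cat.), 4 Å molecular sieves, rt
Reagents that add atoms: methanol, CO
Why: Acid-catalysed transetherification of a vinylogous ester (methanol adds at the β-carbon to the mixed ketal, then ethanol leaves) should exchange the alkoxy group, the excess of methanol driving the equilibrium along the same pathway as the known acid hydrolysis of this enol ether.

Step 9
Reactants: 11 triisopropyl{[(4R)-7-methyl-4-(prop-1-en-2-yl)-7-(triethylsilyloxy)oct-1-yn-1-yl]oxy}silane; 13 3-methoxycyclobut-2-en-1-one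
Product: 18 5-methoxy-2-[(2R)-5-methyl-2-(prop-1-en-2-yl)-5-(triethylsilyloxy)hexyl]-3-(triisopropylsilyloxy)phenol, via methoxy vinylketene 14 (not isolated), via vinylcyclobutenone adduct 15 (not isolated), via dienylketene 16 (not isolated), via cyclohexadienone tautomer 17 (not isolated)
Conditions: 13 (1.3 equiv), toluene, 80 → 110 °C, sealed tube, argon
Reagents that add atoms: none
Why: Heating opens 13 by a 4π electrocyclic reaction to methoxy vinylketene 14, whose ketene C=C adds [2+2] to the electron-rich triple bond of 11 to give 4-vinylcyclobutenone 15, and a second 4π opening of 15 leads to dienylketene 16. This is the Danheiser benzannulation of a cyclobutenone with a trialkylsiloxyalkyne, the established way to resorcinol monosilyl ethers, applied here to a 3-alkoxycyclobutenone, a less common partner that is nonetheless known to open thermally to its vinylketene. Ring A closes by thermal disrotatory 6π electrocyclisation of 16, which joins the ketene carbon to the terminal =CH2 carbon, and cyclohexadienone 17 then enolises to the aromatic phenol 18. No stereocentre is created, because the sp3 carbons of 15 and 17 are transient, and the (R) centre, two bonds from the alkyne and without an acidic hydrogen, cannot epimerise under neutral thermal conditions. The step needs regioselectivity in the [2+2] event, and the polarisation of the ynol ether secures it: the nucleophilic alkyne carbon remote from oxygen (the one carrying the side-chain CH2) bonds to the electrophilic ketene carbonyl carbon, so the chain is placed between the new C–OH and the C–OSi carbons with OMe para to it. Chemoselectivity follows from the same polarisation, since the isopropenyl group is a far weaker ketenophile than the ynol ether and the tertiary hydroxyl is silylated.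

Step 10
Reactants: 18 5-methoxy-2-[(2R)-5-methyl-2-(prop-1-en-2-yl)-5-(triethylsilyloxy)hexyl]-3-(triisopropylsilyloxy)phenol
Product: 19 5-methoxy-2-[(2R)-5-methyl-2-(prop-1-en-2-yl)-5-(triethylsilyloxy)hexyl]benzene-1,3-diol
Conditions: Bu4NF/AcOH (1:1, 1.05 equiv), THF, 0 °C
Reagents that add atoms: none
Why: Fluoride-induced Si–O cleavage is far faster for an aryl silyl ether, which releases a phenoxide, than for a hindered tertiary alkyl silyl ether, so buffered fluoride at 0 °C should unmask only the phenol and give a resorcinol whose two free ring positions are equivalent by rotation about the aryl–CH2 bond.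

Step 11
Reactants: 19 5-methoxy-2-[(2R)-5-methyl-2-(prop-1-en-2-yl)-5-(triethylsilyloxy)hexyl]benzene-1,3-diol
Product: 20 5-methoxy-1,3-bis(methoxymethoxy)-2-[(2R)-5-methyl-2-(prop-1-en-2-yl)-5-(triethylsilyloxy)hexyl]benzene
Conditions: NaH, MOMCl, DMF, 0 °C → rt
Reagents that add atoms: chloromethyl methyl ether, COCCl
Why: Williamson-type O-alkylation of the two sodium phenoxides with the hard electrophile MOMCl gives the bis-MOM ether, which supplies the directing groups for the ortho-lithiation in step 14.

Step 12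
Reactants: 21 2,4-dihydroxybenzaldehyde
Product: 22 2,4-bis(methoxymethoxy)benzaldehyde
Conditions: MOMCl, K2CO3, acetone, reflux
Reagents that add atoms: chloromethyl methyl ether, COCCl
Why: Phenol O-alkylation with MOMCl and K2CO3 is the standard preparation of this aldehyde, and heating with excess reagent is planned because the 2-hydroxyl is hydrogen-bonded to the formyl group.

Step 13
Reactants: 22 2,4-bis(methoxymethoxy)benzaldehyde
Product: 23 (2E)-3-[2,4-bis(methoxymethoxy)phenyl]-N-methoxy-N-methylprop-2-enamide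
Conditions: (EtO)2P(O)CH2C(O)N(OMe)Me, NaH, THF, 0 °C → rt
Reagents that add atoms: diethyl {2-[methoxy(methyl)amino]-2-oxoethyl}phosphonate, CCOP(=O)(OCC)CC(=O)N(C)OC
Why: Horner–Wadsworth–Emmons olefination with the stabilised amide phosphonate anion should give the E-alkene, since the reversible addition funnels through the less crowded anti oxaphosphetane.

Step 14
Reactants: 20 5-methoxy-1,3-bis(methoxymethoxy)-2-[(2R)-5-methyl-2-(prop-1-en-2-yl)-5-(triethylsilyloxy)hexyl]benzene; 23 (2E)-3-[2,4-bis(methoxymethoxy)phenyl]-N-methoxy-N-methylprop-2-enamide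
Product: 26 (2E)-3-[2,4-bis(methoxymethoxy)phenyl]-1-{6-methoxy-2,4-bis(methoxymethoxy)-3-[(2R)-5-methyl-2-(prop-1-en-2-yl)-5-(triethylsilyloxy)hexyl]phenyl}prop-2-en-1-one, via aryllithium 24 (not isolated), via lithium hemiaminal chelate 25 (not isolated)
Conditions: n-BuLi (1.05 equiv), THF, 0 °C; then 23, −78 → 0 °C; aq. NH4Cl
Reagents that add atoms: none
Why: Directed ortho-metalation followed by Weinreb ketone synthesis: n-BuLi should remove the ring hydrogen flanked by the OMOM and OMe groups (both such positions are equivalent), and 1,2-addition of aryllithium 24 to the N-methoxy-N-methylamide gives the chelated tetrahedral adduct 25, which cannot take up a second nucleophile and releases the E-enone only on aqueous quench.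

Step 15
Reactants: 26 (2E)-3-[2,4-bis(methoxymethoxy)phenyl]-1-{6-methoxy-2,4-bis(methoxymethoxy)-3-[(2R)-5-methyl-2-(prop-1-en-2-yl)-5-(triethylsilyloxy)hexyl]phenyl}prop-2-en-1-one
Product: 27 (2E)-1-{2,4-dihydroxy-3-[(2R)-5-hydroxy-5-methyl-2-(prop-1-en-2-yl)hexyl]-6-methoxyphenyl}-3-(2,4-dihydroxyphenyl)prop-2-en-1-one (CNP0356464.1)
Conditions: HCl (3 M aq.), MeOH, rt, dark
Reagents that add atoms: none
Why: Acid-catalysed acetal exchange in methanol removes the four aryl MOM ethers and solvolyses the tertiary triethylsilyl ether in one operation, and dilute acid at room temperature is the usual way to unmask MOM-protected prenylated 2'-hydroxychalcones without adding the phenols to the alkene or closing the flavanone.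

**Compound list**

1 | (R)-(+)-limonene, (4R)-1-methyl-4-(prop-1-en-2-yl)cyclohex-1-ene | CC1=CC[C@@H](CC1)C(C)=C | starting material
2 | (4R)-1-methyl-4-(prop-1-en-2-yl)-7-oxabicyclo[4.1.0]heptane (limonene 1,2-oxide, mixture of epoxide diastereomers) | CC12OC1C[C@@H](CC2)C(C)=C | intermediate
3 | (4R)-1-methyl-4-(prop-1-en-2-yl)cyclohexane-1,2-diol (limonene-1,2-diol, diastereomer mixture) | CC1(O)C(O)C[C@@H](CC1)C(C)=C | intermediate (not isolated)
4 | (3R)-6-oxo-3-(prop-1-en-2-yl)heptanal | C=C(C)[C@H](CCC(C)=O)CC=O | intermediate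
5 | (3R)-6-oxo-3-(prop-1-en-2-yl)heptanoic acid | C=C(C)[C@H](CCC(C)=O)CC(=O)O | intermediate
6 | methyl (3R)-6-oxo-3-(prop-1-en-2-yl)heptanoate | C=C(C)[C@H](CCC(C)=O)CC(=O)OC | intermediate
7 | methyl (3R)-6-hydroxy-6-methyl-3-(prop-1-en-2-yl)heptanoate | C=C(C)[C@H](CCC(C)(C)O)CC(=O)OC | intermediate
8 | methyl (3R)-6-methyl-3-(prop-1-en-2-yl)-6-(triethylsilyloxy)heptanoate | C=C(C)[C@H](CCC(C)(C)O[Si](CC)(CC)CC)CC(=O)OC | intermediate
9 | lithium (4R)-1,1-dibromo-7-methyl-4-(prop-1-en-2-yl)-7-(triethylsilyloxy)oct-1-en-2-olate (lithium dibromoenolate) | C=C(C)[C@H](CCC(C)(C)O[Si](CC)(CC)CC)CC([O-])=C(Br)Br.[Li+] | intermediate (not isolated)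
10 | lithium (4R)-7-methyl-4-(prop-1-en-2-yl)-7-(triethylsilyloxy)oct-1-yn-1-olate (lithium ynolate) | C=C(C)[C@H](CCC(C)(C)O[Si](CC)(CC)CC)CC#C[O-].[Li+] | intermediate (not isolated)
11 | triisopropyl{[(4R)-7-methyl-4-(prop-1-en-2-yl)-7-(triethylsilyloxy)oct-1-yn-1-yl]oxy}silane (siloxyalkyne) | C=C(C)[C@H](CCC(C)(C)O[Si](CC)(CC)CC)CC#CO[Si](C(C)C)(C(C)C)C(C)C | intermediate
12 | 3-ethoxycyclobut-2-en-1-one | CCOC1=CC(=O)C1 | starting material
13 | 3-methoxycyclobut-2-en-1-one | COC1=CC(=O)C1 | intermediate
14 | 3-methoxybuta-1,3-dien-1-one (methoxy vinylketene) | C=C(OC)C=C=O | intermediate (not isolated)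
15 | 4-(1-methoxyethenyl)-2-[(2R)-5-methyl-2-(prop-1-en-2-yl)-5-(triethylsilyloxy)hexyl]-3-(triisopropylsilyloxy)cyclobut-2-en-1-one (epimers at C4) | C=C(C)[C@H](CCC(C)(C)O[Si](CC)(CC)CC)CC1=C(O[Si](C(C)C)(C(C)C)C(C)C)C(C(=C)OC)C1=O | intermediate (not isolated)
16 | (3E)-5-methoxy-2-[(2R)-5-methyl-2-(prop-1-en-2-yl)-5-(triethylsilyloxy)hexyl]-3-(triisopropylsilyloxy)hexa-1,3,5-trien-1-one (dienylketene, ketene and methoxyvinyl groups cis) | C=C(C)[C@H](CCC(C)(C)O[Si](CC)(CC)CC)CC(=C=O)/C(O[Si](C(C)C)(C(C)C)C(C)C)=C\C(=C)OC | intermediate (not isolated)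
17 | 5-methoxy-2-[(2R)-5-methyl-2-(prop-1-en-2-yl)-5-(triethylsilyloxy)hexyl]-3-(triisopropylsilyloxy)cyclohexa-2,4-dien-1-one | C=C(C)[C@H](CCC(C)(C)O[Si](CC)(CC)CC)CC1=C(O[Si](C(C)C)(C(C)C)C(C)C)C=C(OC)CC1=O | intermediate (not isolated)
18 | 5-methoxy-2-[(2R)-5-methyl-2-(prop-1-en-2-yl)-5-(triethylsilyloxy)hexyl]-3-(triisopropylsilyloxy)phenol | C=C(C)[C@H](CCC(C)(C)O[Si](CC)(CC)CC)Cc1c(O)cc(OC)cc1O[Si](C(C)C)(C(C)C)C(C)C | intermediate
19 | 5-methoxy-2-[(2R)-5-methyl-2-(prop-1-en-2-yl)-5-(triethylsilyloxy)hexyl]benzene-1,3-diol | C=C(C)[C@H](CCC(C)(C)O[Si](CC)(CC)CC)Cc1c(O)cc(OC)cc1O | intermediate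
20 | 5-methoxy-1,3-bis(methoxymethoxy)-2-[(2R)-5-methyl-2-(prop-1-en-2-yl)-5-(triethylsilyloxy)hexyl]benzene | C=C(C)[C@H](CCC(C)(C)O[Si](CC)(CC)CC)Cc1c(OCOC)cc(OC)cc1OCOC | intermediate
21 | 2,4-dihydroxybenzaldehyde | O=Cc1ccc(O)cc1O | starting material
22 | 2,4-bis(methoxymethoxy)benzaldehyde | COCOc1ccc(C=O)c(OCOC)c1 | intermediate
23 | (2E)-3-[2,4-bis(methoxymethoxy)phenyl]-N-methoxy-N-methylprop-2-enamide | COCOc1ccc(/C=C/C(=O)N(C)OC)c(OCOC)c1 | intermediate
24 | {6-methoxy-2,4-bis(methoxymethoxy)-3-[(2R)-5-methyl-2-(prop-1-en-2-yl)-5-(triethylsilyloxy)hexyl]phenyl}lithium (aryllithium) | C=C(C)[C@H](CCC(C)(C)O[Si](CC)(CC)CC)Cc1c(OCOC)cc(OC)c([Li])c1OCOC | intermediate (not isolated)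
25 | lithium (2E)-3-[2,4-bis(methoxymethoxy)phenyl]-1-[methoxy(methyl)amino]-1-{6-methoxy-2,4-bis(methoxymethoxy)-3-[(2R)-5-methyl-2-(prop-1-en-2-yl)-5-(triethylsilyloxy)hexyl]phenyl}prop-2-en-1-olate (lithium hemiaminal chelate, carbinol carbon uncontrolled) | C=C(C)[C@H](CCC(C)(C)O[Si](CC)(CC)CC)Cc1c(OCOC)cc(OC)c(C([O-])(N(C)OC)/C=C/c2ccc(OCOC)cc2OCOC)c1OCOC.[Li+] | intermediate (not isolated)
26 | (2E)-3-[2,4-bis(methoxymethoxy)phenyl]-1-{6-methoxy-2,4-bis(methoxymethoxy)-3-[(2R)-5-methyl-2-(prop-1-en-2-yl)-5-(triethylsilyloxy)hexyl]phenyl}prop-2-en-1-one | C=C(C)[C@H](CCC(C)(C)O[Si](CC)(CC)CC)Cc1c(OCOC)cc(OC)c(C(=O)/C=C/c2ccc(OCOC)cc2OCOC)c1OCOC | intermediate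
27 | (2E)-1-{2,4-dihydroxy-3-[(2R)-5-hydroxy-5-methyl-2-(prop-1-en-2-yl)hexyl]-6-methoxyphenyl}-3-(2,4-dihydroxyphenyl)prop-2-en-1-one | C=C(C)[C@H](CCC(C)(C)O)Cc1c(O)cc(OC)c(C(=O)/C=C/c2ccc(O)cc2O)c1O | target

**Step count**

Total step count: 15. Longest linear sequence: 12 steps (steps 1–7, 9, 10, 11, 14 and 15, from (R)-limonene).

**Steps most likely to fail**

Step 9. The donor-substituted cyclobutenone may open too slowly at temperatures the ynol silyl ether tolerates, or the methoxy vinylketene may oligomerise faster than the alkyne captures it. The fallback sets out from siloxyalkyne 11 and comes back at phenol 18. It generates the same vinylketene 14 at room temperature by photochemical Wolff rearrangement instead of thermal ring opening, the light-driven variant of this benzannulation, which is known with siloxyalkynes. 3-Methoxybut-3-en-2-one is trifluoroacetylated (LiN(SiMe3)2, CF3CO2CH2CF3, THF, −78 °C) to 1,1,1-trifluoro-5-methoxyhex-5-ene-2,4-dione F1. Detrifluoroacetylative diazo transfer (MsN3, Et3N, H2O, MeCN) then gives 1-diazo-3-methoxybut-3-en-2-one F2. Irradiation of F2 with 11 in 1,2-dichloroethane (medium-pressure mercury lamp, rt), followed by warming to 80 °C, should carry 14 through 15, 16 and 17 to 18.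

Step 7. Bromine–lithium exchange may be incomplete, the bromo enolate may be protonated before it rearranges, silylation may go to carbon, or the ynol silyl ether may hydrolyse during isolation. The fallback sets out from ester 8 and comes back at siloxyalkyne 11 through ynolate 10, making the ynolate by oxidation of an acetylide instead of by carbenoid rearrangement. Reduction with i-Bu2AlH (CH2Cl2, −78 °C) gives (3R)-6-methyl-3-(prop-1-en-2-yl)-6-(triethylsilyloxy)heptanal F3. Ohira–Bestmann alkynylation (dimethyl (1-diazo-2-oxopropyl)phosphonate, K2CO3, MeOH) gives (4R)-7-methyl-4-(prop-1-en-2-yl)-7-(triethylsilyloxy)oct-1-yne F4. Deprotonation with n-BuLi gives the lithium acetylide F5. Its oxidation with lithium tert-butyl peroxide (from t-BuOOH and LiN(SiMe3)2, THF, −78 → 0 °C), a known route to lithium ynolates, gives 10, and i-Pr3SiOTf at −78 °C then gives 11.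

Step 15. Under protic acid the phenols flanking the side chain may add across the protonated isopropenyl group (chroman formation), the tertiary alcohol may ionise (elimination or methyl ether formation), or the freed 2'-hydroxyl may close onto the enone to the flavanone before all acetals are gone. The fallback sets out from 26 and comes back at 27 by a non-protic, two-stage unmasking. Me3SiOTf with 2,2'-bipyridyl (CH2Cl2, 0 °C) exchanges each aryl MOM ether for an aryl trimethylsilyl ether through an N-(methoxymethyl)bipyridinium salt, giving the tetrakis(trimethylsilyl) ether F6. Water hydrolyses F6 on work-up to the triethylsilyl-protected tetraphenol F7. Buffered fluoride (HF·pyridine, pyridine, THF, 0 °C) then removes the tertiary silyl ether to give 27.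

**Further compounds**

F1 | step 9 | 1,1,1-trifluoro-5-methoxyhex-5-ene-2,4-dione | C=C(OC)C(=O)CC(=O)C(F)(F)F
F2 | step 9 | 1-diazo-3-methoxybut-3-en-2-one | C=C(OC)C(=O)C=[N+]=[N-]
F3 | step 7 | (3R)-6-methyl-3-(prop-1-en-2-yl)-6-(triethylsilyloxy)heptanal | C=C(C)[C@H](CCC(C)(C)O[Si](CC)(CC)CC)CC=O
F4 | step 7 | (4R)-7-methyl-4-(prop-1-en-2-yl)-7-(triethylsilyloxy)oct-1-yne | C=C(C)[C@H](CCC(C)(C)O[Si](CC)(CC)CC)CC#C
F5 | step 7 | [(4R)-7-methyl-4-(prop-1-en-2-yl)-7-(triethylsilyloxy)oct-1-yn-1-yl]lithium | C=C(C)[C@H](CCC(C)(C)O[Si](CC)(CC)CC)CC#C[Li]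
F6 | step 15 | (2E)-3-[2,4-bis(trimethylsilyloxy)phenyl]-1-{6-methoxy-3-[(2R)-5-methyl-2-(prop-1-en-2-yl)-5-(triethylsilyloxy)hexyl]-2,4-bis(trimethylsilyloxy)phenyl}prop-2-en-1-one | C=C(C)[C@H](CCC(C)(C)O[Si](CC)(CC)CC)Cc1c(O[Si](C)(C)C)cc(OC)c(C(=O)/C=C/c2ccc(O[Si](C)(C)C)cc2O[Si](C)(C)C)c1O[Si](C)(C)C
F7 | step 15 | (2E)-1-{2,4-dihydroxy-6-methoxy-3-[(2R)-5-methyl-2-(prop-1-en-2-yl)-5-(triethylsilyloxy)hexyl]phenyl}-3-(2,4-dihydroxyphenyl)prop-2-en-1-one | C=C(C)[C@H](CCC(C)(C)O[Si](CC)(CC)CC)Cc1c(O)cc(OC)c(C(=O)/C=C/c2ccc(O)cc2O)c1O
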